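A flat curve tempts one to ask what is holding the reaction back, when the earlier question is whether anything is left to react.

Minutes of the meeting on the flask, which is the beta run followed on. The matter stood so:

| flask | substrate | catalyst | temperature | remark | time |
|---|---|---|---|---|---|
| beta | 0.26 M | 52 mM | 35 °C | the very flask that is asked about, followed so far |  |
| zeta | 0.52 M | 52 mM | 20 °C | run made earlier |  |
| flask | 0.26 M | 52 mM | 35 °C |  | 10 h |

| run | time / h | target / % |
|---|---|---|
| beta | 0.833 | 22 |
| beta | 2.50 | 24 |
| beta | 5.00 | 23 |
| beta | 8.00 | 27 |
| beta | 10.0 | 24 |
| zeta | 0.333 | 5 |
| zeta | 1.00 | 19 |
| zeta | 2.00 | 22 |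
| zeta | 3.00 | 24 |
| zeta | 4.00 | 25 |

(readings scatter by 1.5 percentage points)

- Saturday's: at 10 h raise the temperature by 15 K, then wait 10 h
- Friday's: at 10 h add catalyst, 100% of the amount charged, then wait 10 h
- Tuesday's: change nothing and wait 10 h more
- Monday's: at 10 h take out 90% of the target then present, then wait 10 h

- a species is counted by the substrate in it: one side product counts as two
- what is taken out of target is counted as made
- candidate steps: substrate <-> other conformer; substrate + catalyst -> catalyst + target; catalyst + other conformer -> catalyst + isomer of the product; substrate + target -> side product; substrate -> uncatalysed product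
- additions bring no volume worth counting

1. target, in percent of the substrate first charged, at 10 h
2. the remedy with the largest gain of target, or "none" below 2 percentage points (Saturday's / Friday's / Tuesday's / Monday's / none)
3. target present, with what was taken out counted in, in percent of the substrate first charged, after Saturday's
4. target present, with what was taken out counted in, in percent of the substrate first charged, after Tuesday's

The first item was the level of the beta run: its readings from 2.50 h on average 24.5%, and they carry a scatter of 1.5 percentage points.

I then proposed treating substrate and other conformer as in balance at every moment, so that they form one pool, draining pseudo-first-order under an unchanged catalyst. The gap to the level then measures what remains of that pool. The first beta reading gives 0.253 h for the pool half-life, the time in which substrate and other conformer together halve. I warned that this is a rough reading, since its gap of 2.5 points stands against that scatter.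

Still, 10 h is 39.5 such half-lives, so I reckoned the pool at 10 h at <0.001% of the substrate charged, put now, g1 and g3 at the level, and named none of the remedies as best.

The forecaster gave 24.6% for now, 25.8% for g1, 25.2% for g3 and none as best. It agreed with me on the choice but differed on the two later values, because it allowed that “heat or waiting carries a modest upside risk”.

The flask gives 24.6% for now, 24.6% for g1 and 24.6% for g3, and best is none, as the forecast said.

    substrate ⇌ other conformer, settled at all times (K = 4.50, ΔH = 4.00 kJ mol⁻¹)
    substrate + catalyst → catalyst + target (k = 0.0230 M⁻¹ s⁻¹, Ea = 60.0 kJ mol⁻¹)
    catalyst + other conformer → catalyst + isomer of the product (k = 0.0120 M⁻¹ s⁻¹, Ea = 72.0 kJ mol⁻¹)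
    substrate + target → side product (k = 0.00410 M⁻¹ s⁻¹, Ea = 64.0 kJ mol⁻¹)
    substrate → uncatalysed product (k = 1.60 × 10⁻⁴ s⁻¹, Ea = 104 kJ mol⁻¹)
    (constants at 35 °C)

At 1.00 h the flask holds 5.82% as substrate and other conformer, where the pool half-life reckons 6.46%; at 10.0 h they stand at 0% and 0%. The neighbouring flask has 0.013 M of catalyst, a quarter of what the flask was charged with. Scaling the half-life by catalyst gives 1.01 h, so 0.106% of the pool should remain at 10.0 h. That neighbouring flask holds 0% substrate and 0.0149% other conformer then, with target at 16.0% and uncatalysed product at 12.7%.

Readings and results are simulated from invented constants; noise was put on by code.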